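## Retrosynthetic overview

- The three esters go on last. The C–OAng carbon is taken back to a ketone, which gives a trans-fused hydroazulenone (cyclopentane fused to a cycloheptenone).
- The strategy rests on two atoms. One is the methyl-bearing quaternary carbon C8a shared by both rings, which lies between the C–OBz carbon (C1, seven-membered ring) and the C–OAc carbon (C8, five-membered ring). The other is the ring-fusion CH (C5), which lies between the C–OAng carbon (C4a) and the C(OH)iPr carbon (C6).
- Key disconnection C5–C8a: a 1,2-shift of C8a from C4a to C5 in a cis-decalin 4a,6-diol 5-mesylate contracts ring B to the cyclopentane and expands ring A to the cycloheptenone.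
- The precursor comes from (S)-Wieland–Miescher ketone. Ring A is built first (C1 ketone to 3-methyl-2-en-1-ol, with the enone masked as a dithiolane). Ring B follows: C8–O by conjugate borylation, C6–OH by directed reduction, the 4a,5-diol by directed osmylation, then C6 is re-oxidised and the isopropyl group added.
- Ring order: both six-membered rings come with the starting ketone; the five- and seven-membered rings form together in the key step.

Key step: step 16

Remark: locants C1–C8a are those of the Wieland–Miescher ketone and are kept after the skeletal shift; cis and trans always refer to the C8a methyl group; (S)-Wieland–Miescher ketone, angelic acid and N-tert-butylbenzenesulfinimidoyl chloride are taken as commercial.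

## Route

Step 1
Reactants: 1 (S)-Wieland–Miescher ketone
Product: 2 C6 1,3-dithiolane of 1 (C1 ketone free, C4a=C5 kept)
Conditions: HS(CH2)2SH, p-TsOH·H2O (cat.), AcOH, rt
Reagents that add atoms: ethane-1,2-dithiol, SCCS
Why: Acid-catalysed thioketalisation should take the conjugated C6 carbonyl selectively, because the C1 ketone next to the quaternary carbon is hindered, and the double bond of an enone thioketal stays in place.

Step 2
Reactants: 2 C6 1,3-dithiolane of 1
Product: 4 C6-dithiolane 2,4a(5)-dien-1-one, via lithium enolate 3 (not isolated)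
Conditions: LDA, THF, −78 °C; then PhS(Cl)=N-t-Bu, −78 °C
Reagents that add atoms: none
Why: Mukaiyama dehydrogenation of a ketone enolate: C2 is the only enolisable position, the α-sulfilimine eliminates at low temperature, and no palladium is used that the dithiolane would bind.

Step 3
Reactants: 4 C6-dithiolane 2,4a(5)-dien-1-one; 5 methyllithium (used as lithium dimethylcuprate)
Product: 7 C6-dithiolane 3-methyl-2,4a(5)-dien-1-one, via lithium enolate 6 (not isolated)
Conditions: MeLi (2 equiv), CuI, Et2O, −78 → −20 °C; then PhS(Cl)=N-t-Bu, THF, −78 °C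
Reagents that add atoms: methyllithium, [Li]C
Why: Cuprate conjugate addition puts the methyl group on C3, and the enolate so formed is dehydrogenated in the same flask as in step 2, so the C3 stereocentre is removed again.

Step 4
Reactants: 7 C6-dithiolane 3-methyl-2,4a(5)-dien-1-one
Product: 8 C6-dithiolane 3-methyl-2,4a(5)-dien-1-ol (1-OH cis to the 8a-methyl)
Conditions: NaBH4, CeCl3·7H2O, MeOH, −78 → 0 °C
Reagents that add atoms: none
Why: Luche 1,2-reduction: hydride should enter C1 anti to the angular methyl on the neighbouring carbon (C8 is still an unsubstituted CH2), which sets the C1 hydroxyl cis to the methyl.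

Step 5
Reactants: 8 C6-dithiolane 3-methyl-2,4a(5)-dien-1-ol
Product: 9 1-O-PMB ether of 8
Conditions: NaH, PMBCl, n-Bu4NI (cat.), DMF, 0 °C → rt
Reagents that add atoms: 4-methoxybenzyl chloride, COc1ccc(CCl)cc1
Why: Williamson etherification, safe here because the enone is masked and no base-sensitive carbonyl is present.

Step 6
Reactants: 9 1-O-PMB ether of 8
Product: 10 1-OPMB-3-methyl-2,4a(5)-dien-6-one (1-OPMB cis to the 8a-methyl)
Conditions: MeI, CaCO3, MeCN/H2O (4:1), 45 °C
Reagents that add atoms: water, O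
Why: Alkylative hydrolysis of the dithiolane: S-methylation opens it to an allylic thionium ion that water captures, and the carbonate buffer should keep the skipped C2=C3 alkene and the PMB ether intact.

Step 7
Reactants: 10 1-OPMB-3-methyl-2,4a(5)-dien-6-one
Product: 12 1-OPMB-3-methyl-2,4a(5),7-trien-6-one, via lithium dienolate 11 (not isolated)
Conditions: LDA, THF, −78 °C; then PhS(Cl)=N-t-Bu, −78 °C
Reagents that add atoms: none
Why: Kinetic deprotonation of the enone at the α′-CH2 (C7) gives the cross-conjugated dienolate, and Mukaiyama dehydrogenation then introduces the C7=C8 double bond.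

Step 8
Reactants: 12 1-OPMB-3-methyl-2,4a(5),7-trien-6-one
Product: 14 8-hydroxy-1-OPMB-3-methyl-2,4a(5)-dien-6-one (8-OH trans to the 8a-methyl), via pinacol boronate 13 (not isolated)
Conditions: B2pin2, CuCl (5 mol%), Xantphos (5 mol%), NaOt-Bu (10 mol%), MeOH (2 equiv), THF, 0 °C; then NaBO3·4H2O, THF/H2O, rt
Reagents that add atoms: sodium perborate, [Na+].[Na+].O[B-]1(O)OO[B-](O)(O)OO1
Why: Copper-catalysed conjugate borylation then oxidation with retention: the boryl group should add at C8, the only β-carbon bearing hydrogen, from the face anti to the 8a-methyl (on that face C1 carries only hydrogen), so the hydroxyl ends trans to the methyl.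

Step 9
Reactants: 14 8-hydroxy-1-OPMB-3-methyl-2,4a(5)-dien-6-one
Product: 15 6,8-diol (6-OH cis, 8-OH trans to the 8a-methyl)
Conditions: Me4NBH(OAc)3, MeCN/AcOH (1:1), −20 °C
Reagents that add atoms: none
Why: Evans–Saksena reduction: the borohydride bound to the C8 oxygen delivers hydride to the same face of the C6 carbonyl, which should give the anti-1,3-diol with the C6 hydroxyl cis to the methyl.

Step 10
Reactants: 15 6,8-diol
Product: 17 6-O-TES 8-O-TBS bis-ether, via 6-O-TES ether 16 (not isolated)
Conditions: TESCl (1.05 equiv), imidazole, CH2Cl2, −20 °C; then 2,6-lutidine, TBSOTf, −20 → 0 °C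
Reagents that add atoms: chlorotriethylsilane, CC[Si](Cl)(CC)CC; tert-butyldimethylsilyl triflate, CC(C)(C)[Si](C)(C)OS(=O)(=O)C(F)(F)F
Why: Stepwise silylation by steric differentiation: the unhindered allylic C6 hydroxyl takes the TES group first, and the neopentylic C8 hydroxyl then reacts only with the silyl triflate.

Step 11
Reactants: 17 6-O-TES 8-O-TBS bis-ether
Product: 18 8-O-TBS allylic alcohol (6-OH free, cis to the 8a-methyl)
Conditions: PPTS (cat.), MeOH/CH2Cl2, 0 °C
Reagents that add atoms: none
Why: Acid-catalysed methanolysis should remove the secondary TES ether much faster than the hindered TBS ether or the PMB ether.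

Step 12
Reactants: 18 8-O-TBS allylic alcohol
Product: 20 cis-decalin 4a,5,6-triol (all three OH cis to the 8a-methyl), via osmate ester 19 (not isolated)
Conditions: OsO4 (1.05 equiv), TMEDA (1.1 equiv), CH2Cl2, −78 °C; then aq. Na2SO3, THF, 60 °C
Reagents that add atoms: osmium tetroxide, O=[Os](=O)(=O)=O
Why: Hydroxyl-directed dihydroxylation with OsO4·TMEDA: the reagent hydrogen-bonds to the C6 hydroxyl and should add to the C4a=C5 alkene on that face (the opposite face carries the axial C8 silyl ether), faster than to the non-directed C2=C3 alkene, which sets C4a–O and C5–O syn and cis to the methyl.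

Step 13
Reactants: 20 cis-decalin 4a,5,6-triol
Product: 21 4a,5-dihydroxy-6-ketone
Conditions: IBX (1.2 equiv), DMSO, rt
Reagents that add atoms: none
Why: IBX oxidation should take the axial, less hindered C6 carbinol, since the C5 hydroxyl sits next to the fully substituted C4a, the tertiary hydroxyl is inert, and IBX does not cleave 1,2-diols.

Step 14
Reactants: 21 4a,5-dihydroxy-6-ketone; 22 isopropylmagnesium chloride
Product: 23 6-isopropyl-4a,5,6-triol (6-OH cis, isopropyl trans to the 8a-methyl)
Conditions: CeCl3 (anhydrous), i-PrMgCl (5 equiv), THF, −78 °C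
Reagents that add atoms: isopropylmagnesium chloride, CC(C)[Mg]Cl
Why: Organocerium 1,2-addition (low basicity, so no enolisation or retro-aldol): in the chair of the cis-decalin the axial C4a oxygen blocks the axial approach to C6, so the isopropyl group should enter equatorially and the new hydroxyl ends axial, cis to the 4a- and 5-oxygens.

Step 15
Reactants: 23 6-isopropyl-4a,5,6-triol
Product: 24 5-mesylate of 23 (cis-decalin 4a,6-diol 5-mesylate)
Conditions: MsCl, Et3N, CH2Cl2, −20 → 0 °C
Reagents that add atoms: methanesulfonyl chloride, CS(=O)(=O)Cl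
Why: Sulfonylation through sulfene should reach only the secondary C5 hydroxyl and leave the two tertiary hydroxyls free.

Step 16
Reactants: 24 5-mesylate of 23
Product: 26 trans-fused hydroazulenone (C4a ketone, C5–H trans to the 8a-methyl, 6-OH free), via aluminium alkoxide 25 (not isolated)
Conditions: Et3Al (3 equiv), CH2Cl2, −78 → 0 °C; Rochelle salt work-up
Reagents that add atoms: none
Why: Et3Al turns both tertiary hydroxyls into aluminium alkoxides and, as a Lewis acid, loosens the equatorial C5 mesylate; the C4a–C8a σ-bond, antiperiplanar to C5–OMs in the chair with equatorial isopropyl, shifts to C5 as mesylate leaves and the C4a oxygen becomes the carbonyl (semipinacol rearrangement of a 2-hydroxy sulfonate). The closest known reactions are the organoaluminium-promoted pinacol-type rearrangement of β-mesyloxy alcohols and the ring contraction of decalin-diol monosulfonates to hydroazulenones. No ring is closed by cyclisation: the one new bond C5–C8a contracts ring B to the cyclopentane (C5–C6–C7–C8–C8a) and expands ring A to the cycloheptenone (C8a–C1–C2–C3–C4–C4a–C5) in a suprafacial 1,2-shift. The new stereocentre C5 is set by inversion (C8a enters anti to the leaving group) with retention at the migrating C8a, and because the mesylate is cis to the angular methyl the ring-fusion hydrogen ends trans to it. The step needs C8a to migrate rather than the C7 methylene, which the C6 alkoxide could push across the equally antiperiplanar C6–C7 bond; the fully substituted C8a is the better migrating group, and no epoxide can form because both flanking oxygens are cis to the mesylate. The non-basic, low-temperature medium should leave the β,γ-enone unconjugated and the C5–H unepimerised.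

Step 17
Reactants: 26 trans-fused hydroazulenone
Product: 27 C4a alcohol (4a-OH trans to the 8a-methyl, cis to the C5–H)
Conditions: Me4NBH(OAc)3, MeCN/AcOH (1:1), −30 °C
Reagents that add atoms: none
Why: Evans–Saksena reduction directed by the tertiary C6 hydroxyl: internal hydride delivery should give the 1,3-anti diol, which sets the C4a carbinol, and the acidic medium avoids enolisation of the β,γ-enone.

Step 18
Reactants: 27 C4a alcohol; 28 angelic acid
Product: 29 4a-angelate
Conditions: angelic acid, 2,4,6-Cl3C6H2COCl, Et3N, toluene, rt; then 27, 75 °C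
Reagents that add atoms: angelic acid, C/C=C(/C)C(=O)O
Why: Yamaguchi-type esterification through the preformed mixed anhydride, without a nucleophilic catalyst, should acylate the secondary hydroxyl without Z-to-E isomerisation to the tiglate, while the tertiary hydroxyl stays free.

Step 19
Reactants: 29 4a-angelate
Product: 30 1-alcohol (PMB removed)
Conditions: DDQ (1.3 equiv), CH2Cl2/pH 7 buffer (10:1), 0 °C
Reagents that add atoms: none
Why: Oxidative PMB cleavage by DDQ through the benzylic oxocarbenium ion; the silyl ether, the angelate and the trisubstituted alkene should not react at 0 °C.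

Step 20
Reactants: 30 1-alcohol; 31 benzoyl chloride
Product: 32 1-benzoate
Conditions: BzCl, pyridine, DMAP (cat.), CH2Cl2, 0 °C → rt
Reagents that add atoms: benzoyl chloride, O=C(Cl)c1ccccc1
Why: Acylation of the only secondary hydroxyl (allylic C1–OH); the tertiary C6 hydroxyl is too hindered to react.

Step 21
Reactants: 32 1-benzoate
Product: 33 8-alcohol (TBS removed)
Conditions: HF·pyridine, pyridine, THF, 0 °C → rt
Reagents that add atoms: none
Why: Buffered fluoride desilylation; the esters should survive, and acyl migration from C1 is unlikely because the C1 and C8 oxygens are trans across the quaternary carbon.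

Step 22
Reactants: 33 8-alcohol; 34 acetic anhydride
Product: 35 CNP0248576.1 (target)
Conditions: Ac2O, pyridine, DMAP (cat.), CH2Cl2, rt
Reagents that add atoms: acetic anhydride, CC(=O)OC(C)=O
Why: Acetylation of the secondary C8 hydroxyl, with the tertiary C6 hydroxyl left free as in the target.

## Compound list

1 | (S)-Wieland–Miescher ketone, (8aS)-8a-methyl-3,4,8,8a-tetrahydronaphthalene-1,6(2H,7H)-dione | O=C1CCCC2=CC(=O)CC[C@]12C | starting material
2 | C6 1,3-dithiolane of 1 (C1 ketone free, C4a=C5) | O=C1CCCC2=CC3(SCCS3)CC[C@]12C | intermediate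
3 | lithium C1(2)-enolate of 2 | [Li]OC1=CCCC2=CC3(SCCS3)CC[C@]12C | intermediate
4 | C6-dithiolane 2,4a(5)-dien-1-one | O=C1C=CCC2=CC3(SCCS3)CC[C@]12C | intermediate
5 | methyllithium | [Li]C | starting material
6 | lithium C1(2)-enolate of the 3-methyl ketone (C3 configuration immaterial) | [Li]OC1=CC(C)CC2=CC3(SCCS3)CC[C@]12C | intermediate
7 | C6-dithiolane 3-methyl-2,4a(5)-dien-1-one | O=C1C=C(C)CC2=CC3(SCCS3)CC[C@]12C | intermediate
8 | C6-dithiolane 3-methyl-2,4a(5)-dien-1-ol, 1-OH cis to 8a-Me | O[C@H]1C=C(C)CC2=CC3(SCCS3)CC[C@]12C | intermediate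
9 | 1-O-PMB ether of 8 | COc1ccc(CO[C@H]2C=C(C)CC3=CC4(SCCS4)CC[C@]23C)cc1 | intermediate
10 | 1-OPMB-3-methyl-2,4a(5)-dien-6-one | COc1ccc(CO[C@H]2C=C(C)CC3=CC(=O)CC[C@]23C)cc1 | intermediate
11 | lithium C6(7)-dienolate of 10 | COc1ccc(CO[C@H]2C=C(C)CC3=CC(O[Li])=CC[C@]23C)cc1 | intermediate
12 | 1-OPMB-3-methyl-2,4a(5),7-trien-6-one | COc1ccc(CO[C@H]2C=C(C)CC3=CC(=O)C=C[C@]23C)cc1 | intermediate
13 | 8-(pinacolboryl)-1-OPMB-3-methyl-2,4a(5)-dien-6-one, boryl trans to 8a-Me | COc1ccc(CO[C@H]2C=C(C)CC3=CC(=O)C[C@H](B4OC(C)(C)C(C)(C)O4)[C@]23C)cc1 | intermediate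
14 | 8-hydroxy-1-OPMB-3-methyl-2,4a(5)-dien-6-one, 8-OH trans to 8a-Me | COc1ccc(CO[C@H]2C=C(C)CC3=CC(=O)C[C@H](O)[C@]23C)cc1 | intermediate
15 | 1-OPMB-3-methyl-2,4a(5)-diene-6,8-diol, 6-OH cis and 8-OH trans to 8a-Me | COc1ccc(CO[C@H]2C=C(C)CC3=C[C@@H](O)C[C@H](O)[C@]23C)cc1 | intermediate
16 | 6-O-TES ether of 15 | COc1ccc(CO[C@H]2C=C(C)CC3=C[C@@H](O[Si](CC)(CC)CC)C[C@H](O)[C@]23C)cc1 | intermediate
17 | 6-O-TES 8-O-TBS bis-ether of 15 | COc1ccc(CO[C@H]2C=C(C)CC3=C[C@@H](O[Si](CC)(CC)CC)C[C@H](O[Si](C)(C)C(C)(C)C)[C@]23C)cc1 | intermediate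
18 | 8-O-TBS-1-OPMB-3-methyl-2,4a(5)-dien-6-ol, 6-OH cis to 8a-Me | COc1ccc(CO[C@H]2C=C(C)CC3=C[C@@H](O)C[C@H](O[Si](C)(C)C(C)(C)C)[C@]23C)cc1 | intermediate
19 | 4a,5-osmate(VI) ester·TMEDA of 18, osmate oxygens cis to 6-OH and 8a-Me | O=[Os]4(=O)O[C@]12CC(C)=C[C@H](OCc3ccc(OC)cc3)[C@@]1(C)[C@@H](O[Si](C)(C)C(C)(C)C)C[C@H](O)[C@@H]2O4.CN(C)CCN(C)C | intermediate
20 | cis-decalin 4a,5,6-triol (all OH cis to 8a-Me; 1-OPMB, 8-OTBS, 3-methyl-2-ene) | O[C@]12CC(C)=C[C@H](OCc3ccc(OC)cc3)[C@@]1(C)[C@@H](O[Si](C)(C)C(C)(C)C)C[C@H](O)[C@@H]2O | intermediate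
21 | 4a,5-dihydroxy-6-ketone (1-OPMB, 8-OTBS, 3-methyl-2-ene) | O[C@]12CC(C)=C[C@H](OCc3ccc(OC)cc3)[C@@]1(C)[C@@H](O[Si](C)(C)C(C)(C)C)CC(=O)[C@@H]2O | intermediate
22 | isopropylmagnesium chloride | CC(C)[Mg]Cl | starting material
23 | 6-isopropyl-4a,5,6-triol, 6-OH cis and isopropyl trans to 8a-Me | O[C@]12CC(C)=C[C@H](OCc3ccc(OC)cc3)[C@@]1(C)[C@@H](O[Si](C)(C)C(C)(C)C)C[C@@](O)(C(C)C)[C@@H]2O | intermediate
24 | cis-decalin 4a,6-diol 5-mesylate (1-OPMB, 8-OTBS, 3-methyl-2-ene, 6-isopropyl) | O[C@]12CC(C)=C[C@H](OCc3ccc(OC)cc3)[C@@]1(C)[C@@H](O[Si](C)(C)C(C)(C)C)C[C@@](O)(C(C)C)[C@@H]2OS(C)(=O)=O | intermediate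
25 | 4a,6-bis(diethylaluminium) alkoxide of 24 | CC[Al](CC)O[C@]12CC(C)=C[C@H](OCc3ccc(OC)cc3)[C@@]1(C)[C@@H](O[Si](C)(C)C(C)(C)C)C[C@@](O[Al](CC)CC)(C(C)C)[C@@H]2OS(C)(=O)=O | intermediate
26 | trans-fused hydroazulenone: C4a ketone, C5–H trans to 8a-Me, 6-OH/6-isopropyl, 1-OPMB, 8-OTBS, 3-methyl-2-ene | O=C1CC(C)=C[C@H](OCc3ccc(OC)cc3)[C@@]2(C)[C@@H](O[Si](C)(C)C(C)(C)C)C[C@@](O)(C(C)C)[C@H]12 | intermediate
27 | C4a alcohol of 26, 4a-OH trans to 8a-Me | O[C@H]1CC(C)=C[C@H](OCc3ccc(OC)cc3)[C@@]2(C)[C@@H](O[Si](C)(C)C(C)(C)C)C[C@@](O)(C(C)C)[C@H]12 | intermediate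
28 | angelic acid, (Z)-2-methylbut-2-enoic acid | C/C=C(/C)C(=O)O | starting material
29 | 4a-angelate of 27 | C/C=C(/C)C(=O)O[C@H]1CC(C)=C[C@H](OCc3ccc(OC)cc3)[C@@]2(C)[C@@H](O[Si](C)(C)C(C)(C)C)C[C@@](O)(C(C)C)[C@H]12 | intermediate
30 | 4a-angelate 1-alcohol (8-OTBS) | C/C=C(/C)C(=O)O[C@H]1CC(C)=C[C@H](O)[C@@]2(C)[C@@H](O[Si](C)(C)C(C)(C)C)C[C@@](O)(C(C)C)[C@H]12 | intermediate
31 | benzoyl chloride | O=C(Cl)c1ccccc1 | starting material
32 | 4a-angelate 1-benzoate (8-OTBS) | C/C=C(/C)C(=O)O[C@H]1CC(C)=C[C@H](OC(=O)c2ccccc2)[C@@]2(C)[C@@H](O[Si](C)(C)C(C)(C)C)C[C@@](O)(C(C)C)[C@H]12 | intermediate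
33 | 4a-angelate 1-benzoate 8-alcohol | C/C=C(/C)C(=O)O[C@H]1CC(C)=C[C@H](OC(=O)c2ccccc2)[C@@]2(C)[C@@H](O)C[C@@](O)(C(C)C)[C@H]12 | intermediate
34 | acetic anhydride | CC(=O)OC(C)=O | starting material
35 | CNP0248576.1 | C/C=C(/C)C(=O)O[C@H]1CC(C)=C[C@H](OC(=O)c2ccccc2)[C@@]2(C)[C@@H](OC(C)=O)C[C@@](O)(C(C)C)[C@H]12 | target

Total step count: 22
Longest linear sequence: 22 steps (1 → 35)

## Steps most likely to fail

1. Step 16. The C6 alkoxide may compete as the electron donor, so that the C7 methylene shifts instead of C8a and ring B contracts to an acylcyclopentane; the aluminium aldolate of the product may also open by retro-aldol. The fallback removes the push from C6 and sets out from keto-diol 21. 2-Methoxypropene and PPTS should give the 4a,5-acetonide ketone F1. i-PrMgCl/CeCl3 should then add from the face away from the acetonide to give the tertiary alcohol F2. TESOTf and 2,6-lutidine give the triethylsilyl ether F3. Aqueous acetic acid in THF removes the acetonide to give the 4a,5-diol F4, and MsCl/Et3N gives the mesylate F5. With Et3Al only the free C4a alkoxide can now drive the shift, which should give the silyloxy ketone F6. Buffered HF·pyridine at 0 °C frees the tertiary hydroxyl, and the route is rejoined at 26.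

2. Step 13. The oxidant may not discriminate well between the two secondary hydroxyls, and oxidation may run on to the 5,6-dione. The fallback sets out from triol 20. Bu2SnO in refluxing methanol should give the 5,6-O-dibutylstannylene acetal F7. Brominolysis (NBS, CHCl3, rt) of such acetals of cis-diols oxidises the carbinol of the axial oxygen, here C6, and stops at the hydroxy ketone, so the route is rejoined at 21.

3. Step 8. Borylation at the neopentylic β-carbon may be slow and accompanied by protodeboronation, or the alkoxide co-catalyst may move the C2=C3 double bond into conjugation through the doubly activated C4 methylene. The fallback sets out from trienone 12. Nucleophilic epoxidation (H2O2, NaOH, MeOH, 0 °C) should give the 7,8-epoxy enone F8 with the oxygen anti to the 8a-methyl. Reductive opening of the α,β-epoxy ketone with (PhSe)2/NaBH4 in EtOH/AcOH then gives the β-hydroxy enone, and the route is rejoined at 14.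

## Further compounds

F1 | step 16 | 4a,5-acetonide of keto-diol 21 | CC4(C)O[C@]12CC(C)=C[C@H](OCc3ccc(OC)cc3)[C@@]1(C)[C@@H](O[Si](C)(C)C(C)(C)C)CC(=O)[C@@H]2O4
F2 | step 16 | 4a,5-acetonide 6-isopropyl-6-ol (6-OH cis to 8a-Me) | CC4(C)O[C@]12CC(C)=C[C@H](OCc3ccc(OC)cc3)[C@@]1(C)[C@@H](O[Si](C)(C)C(C)(C)C)C[C@@](O)(C(C)C)[C@@H]2O4
F3 | step 16 | 6-O-TES ether of F2 | CC4(C)O[C@]12CC(C)=C[C@H](OCc3ccc(OC)cc3)[C@@]1(C)[C@@H](O[Si](C)(C)C(C)(C)C)C[C@@](O[Si](CC)(CC)CC)(C(C)C)[C@@H]2O4
F4 | step 16 | 6-O-TES 4a,5-diol | O[C@]12CC(C)=C[C@H](OCc3ccc(OC)cc3)[C@@]1(C)[C@@H](O[Si](C)(C)C(C)(C)C)C[C@@](O[Si](CC)(CC)CC)(C(C)C)[C@@H]2O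
F5 | step 16 | 6-O-TES 4a-ol 5-mesylate | O[C@]12CC(C)=C[C@H](OCc3ccc(OC)cc3)[C@@]1(C)[C@@H](O[Si](C)(C)C(C)(C)C)C[C@@](O[Si](CC)(CC)CC)(C(C)C)[C@@H]2OS(C)(=O)=O
F6 | step 16 | 6-O-TES trans-hydroazulenone | O=C1CC(C)=C[C@H](OCc3ccc(OC)cc3)[C@@]2(C)[C@@H](O[Si](C)(C)C(C)(C)C)C[C@@](O[Si](CC)(CC)CC)(C(C)C)[C@H]12
F7 | step 13 | 5,6-O-dibutylstannylene acetal of triol 20 | O[C@]12CC(C)=C[C@H](OCc3ccc(OC)cc3)[C@@]1(C)[C@@H](O[Si](C)(C)C(C)(C)C)C[C@H](O[Sn]4(CCCC)CCCC)[C@@H]2O4
F8 | step 8 | 7,8-epoxy-1-OPMB-3-methyl-2,4a(5)-dien-6-one, epoxide trans to 8a-Me | COc1ccc(CO[C@H]2C=C(C)CC3=CC(=O)[C@@H]4O[C@@H]4[C@]23C)cc1
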